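**Plan**

- Retrosynthesis: the 8-O-methyl bond is cut first. Ring A is then opened at C4a–C5 and C8–C8a, which leaves a 3-methoxy-2-(4-methoxyphenyl)-4-pyranone metallated at its C5 and a four-carbon cyclobutenone unit made from dimethyl squarate. The pyranone C5–Sn, C2–aryl and C2–Br bonds lead back to pyromeconic acid.
- Feature used: in the target C5 carries H while C6, C7 and C8 carry three adjacent oxygens. These four A-ring carbons map onto CH, C(OMe), C(OMe) and C=O of a 4-substituted 2,3-dimethoxycyclobutenone, and C4a/C8a are the C5=C6 alkene carbons of the preformed pyranone (ring C).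
- Forward order: ring C is bought, ring B is attached at C2 by Suzuki coupling, C5 is iodinated and stannylated, and ring A is closed last by Stille coupling, 4π opening and 6π closure. The C8 phenol is then methylated.
- Stereochemistry: the target has no stereocentre; racemic sp3 centres of intermediates disappear on aromatisation.

Key step: step 8

Remark: the target SMILES contains no stereocentre, axis or stereogenic alkene, so Auranetin is achiral and no enantioselective step is needed. Pyromeconic acid, 4-methoxyphenylboronic acid and dimethyl squarate are taken as purchasable; they replace the furan-based entry to the pyranone, whose halogen-mediated oxidation would endanger the anisyl ring.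

**Route**

Step 1
Reactants: 1 3-hydroxy-4H-pyran-4-one (pyromeconic acid)
Product: 2 2-bromo-3-hydroxy-4H-pyran-4-one
Conditions: NBS (1.0 equiv), MeCN, 0 °C to rt
Reagents that add atoms: N-bromosuccinimide, O=C1CCC(=O)N1Br
Why: electrophilic bromination of the enolic hydroxypyranone should go to C2, the carbon ortho to the hydroxyl, the same site at which kojic acid takes halogens, diazonium ions and Mannich electrophiles.

Step 2
Reactants: 2 2-bromo-3-hydroxy-4H-pyran-4-one
Product: 3 2-bromo-3-methoxy-4H-pyran-4-one
Conditions: MeI, K2CO3, acetone, 55 °C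
Reagents that add atoms: iodomethane, CI
Why: Williamson O-methylation of the acidic enol hydroxyl, as in the routine preparation of maltol methyl ethers.

Step 3
Reactants: 3 2-bromo-3-methoxy-4H-pyran-4-one; 4 4-methoxyphenylboronic acid
Product: 5 3-methoxy-2-(4-methoxyphenyl)-4H-pyran-4-one
Conditions: Pd(dppf)Cl2 (3 mol %), K2CO3, dioxane/H2O, 70 °C
Reagents that add atoms: none
Why: Suzuki–Miyaura coupling of a β-bromo enone (vinylogous acyl bromide), a halide class that undergoes oxidative addition readily, with an electron-rich arylboronic acid.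

Step 4
Reactants: 5 3-methoxy-2-(4-methoxyphenyl)-4H-pyran-4-one
Product: 6 5-iodo-3-methoxy-2-(4-methoxyphenyl)-4H-pyran-4-one
Conditions: I2 (0.6 equiv), CAN (1.1 equiv), MeCN, 60 °C
Reagents that add atoms: iodine, II
Why: oxidative electrophilic iodination at the α-carbon of the vinylogous ester (pyranone C5), the reagent pair used for 3-iodination of methoxylated flavones; C3 is blocked and the anisyl ring is deactivated by conjugation to the enone.

Step 5
Reactants: 6 5-iodo-3-methoxy-2-(4-methoxyphenyl)-4H-pyran-4-one
Product: 7 3-methoxy-2-(4-methoxyphenyl)-5-(tributylstannyl)-4H-pyran-4-one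
Conditions: (Bu3Sn)2, Pd(PPh3)4 (5 mol %), toluene, 100 °C
Reagents that add atoms: hexabutylditin, CCCC[Sn](CCCC)(CCCC)[Sn](CCCC)(CCCC)CCCC
Why: palladium-catalysed stannylation of an alkenyl iodide with a ditin, as practised on α-iodoenones, 3-iodochromones and 5-iodouracils.

Step 6
Reactants: 8 dimethyl squarate (3,4-dimethoxycyclobut-3-ene-1,2-dione)
Product: 9 racemic 4-hydroxy-2,3-dimethoxycyclobut-2-en-1-one
Conditions: LiAlH(OtBu)3, THF, −78 to −20 °C; then H2O
Reagents that add atoms: none
Why: 1,2-hydride reduction of one squarate carbonyl by a bulky alkoxyaluminium hydride stops at the mono-alcohol because the remaining carbonyl is a far less electrophilic vinylogous ester; the new centre is racemic and is lost later.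

Step 7
Reactants: 9 racemic 4-hydroxy-2,3-dimethoxycyclobut-2-en-1-one
Product: 10 racemic 4-chloro-2,3-dimethoxycyclobut-2-en-1-one
Conditions: PPh3, NCS, CH2Cl2, −20 to 0 °C; used at once
Reagents that add atoms: N-chlorosuccinimide, O=C1CCC(=O)N1Cl
Why: Appel-type deoxychlorination, in which the chlorophosphonium reagent from PPh3 and NCS activates the hydroxyl and chloride displaces it by SN2 at the carbon next to the ketone under acid-free conditions, so the acid-triggered loss of methanol to the semisquarate is avoided.

Step 8
Reactants: 7 3-methoxy-2-(4-methoxyphenyl)-5-(tributylstannyl)-4H-pyran-4-one; 10 racemic 4-chloro-2,3-dimethoxycyclobut-2-en-1-one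
Product: 14 8-hydroxy-3,6,7-trimethoxy-2-(4-methoxyphenyl)-4H-chromen-4-one, via coupled cyclobutenone 11 (not isolated), via dienylketene 12 (not isolated), via keto tautomer 13 (not isolated)
Conditions: Pd2(dba)3 (2.5 mol %), tri(2-furyl)phosphine (10 mol %), CuI (10 mol %), dioxane, 50 °C; then 100 °C
Reagents that add atoms: none
Why: Pd(0) inserts into the C–Cl bond of 10 to give an oxocyclobutenyl–palladium(II) species, and tin-to-palladium transfer of the pyranonyl group (helped by CuI) followed by reductive elimination at the CH terminus forms the flavone C4a–C5 bond (Stille coupling) and gives 11. At 100 °C 11 opens by a thermal conrotatory 4π electrocyclic reaction to the dienylketene 12, whose ketene carbon closes onto the pyranone C6–H carbon in a thermal disrotatory 6π electrocyclisation that forms C8–C8a and the six-membered ring A as dienone 13, which enolises to phenol 14. The closest known reaction type is the palladium-catalysed coupling of 4-chlorocyclobutenones with alkenyl, aryl and heteroaryl stannanes followed by thermal benzannulation to phenols. No stereocentre is created in 14, since the racemic sp3 carbons of 11 and 13 become sp2 on ring opening and enolisation. The step needs C–C bond formation at the chlorine-bearing carbon and not at the methoxy-bearing allylic terminus, which the smaller CH terminus and the retained vinylogous ester conjugation should secure, and it needs closure at one site only, which is fixed because the other neighbour of the pyranone C5 is the C4 carbonyl carbon. Ring opening is reversible, so a ketene isomer that cannot close returns to 11 and only the isomer with the pyranonyl group cis to the ketene drains to product.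

Step 9
Reactants: 14 8-hydroxy-3,6,7-trimethoxy-2-(4-methoxyphenyl)-4H-chromen-4-one
Product: 15 Auranetin (3,6,7,8-tetramethoxy-2-(4-methoxyphenyl)-4H-chromen-4-one)
Conditions: MeI, K2CO3, acetone, 55 °C
Reagents that add atoms: iodomethane, CI
Why: Williamson O-methylation of the only free phenol, a standard operation on hydroxyflavones.

**Compound list**

1 | 3-hydroxy-4H-pyran-4-one (pyromeconic acid) | O=c1ccocc1O | starting material
2 | 2-bromo-3-hydroxy-4H-pyran-4-one | O=c1ccoc(Br)c1O | intermediate
3 | 2-bromo-3-methoxy-4H-pyran-4-one | COc1c(Br)occc1=O | intermediate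
4 | 4-methoxyphenylboronic acid | COc1ccc(B(O)O)cc1 | starting material
5 | 3-methoxy-2-(4-methoxyphenyl)-4H-pyran-4-one | COc1ccc(-c2occc(=O)c2OC)cc1 | intermediate
6 | 5-iodo-3-methoxy-2-(4-methoxyphenyl)-4H-pyran-4-one | COc1ccc(-c2occ(I)c(=O)c2OC)cc1 | intermediate
7 | 3-methoxy-2-(4-methoxyphenyl)-5-(tributylstannyl)-4H-pyran-4-one | COc1ccc(-c2occ([Sn](CCCC)(CCCC)CCCC)c(=O)c2OC)cc1 | intermediate
8 | dimethyl squarate (3,4-dimethoxycyclobut-3-ene-1,2-dione) | COC1=C(OC)C(=O)C1=O | starting material
9 | racemic 4-hydroxy-2,3-dimethoxycyclobut-2-en-1-one | COC1=C(OC)C(O)C1=O | intermediate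
10 | racemic 4-chloro-2,3-dimethoxycyclobut-2-en-1-one | COC1=C(OC)C(Cl)C1=O | intermediate
11 | racemic 5-(2,3-dimethoxy-4-oxocyclobut-2-en-1-yl)-3-methoxy-2-(4-methoxyphenyl)-4H-pyran-4-one | COc1ccc(-c2occ(C3C(OC)=C(OC)C3=O)c(=O)c2OC)cc1 | intermediate (not isolated)
12 | 2,3-dimethoxy-4-[5-methoxy-6-(4-methoxyphenyl)-4-oxo-4H-pyran-3-yl]buta-1,3-dien-1-one, pyranonyl cis to the ketene carbon | COc1ccc(-c2occ(/C=C(/OC)C(OC)=C=O)c(=O)c2OC)cc1 | intermediate (not isolated)
13 | racemic 3,6,7-trimethoxy-2-(4-methoxyphenyl)-8aH-chromene-4,8-dione | COc1ccc(C2=C(OC)C(=O)C3=CC(OC)=C(OC)C(=O)C3O2)cc1 | intermediate (not isolated)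
14 | 8-hydroxy-3,6,7-trimethoxy-2-(4-methoxyphenyl)-4H-chromen-4-one | COc1ccc(-c2oc3c(O)c(OC)c(OC)cc3c(=O)c2OC)cc1 | intermediate
15 | Auranetin, 3,6,7,8-tetramethoxy-2-(4-methoxyphenyl)-4H-chromen-4-one | COc1ccc(-c2oc3c(OC)c(OC)c(OC)cc3c(=O)c2OC)cc1 | target

**Step count**

Total: 9 steps. Longest linear sequence: 7 steps (steps 1, 2, 3, 4, 5, 8, 9); steps 6 and 7 form the second branch.

**Steps most likely to fail**

1. Step 8. Transmetalation of the carbonyl-flanked, electron-poor stannane may be slow, so that protodestannylation or bond formation at the methoxy-bearing terminus of the oxocyclobutenyl–palladium unit competes and the four-carbon piece is lost. The fallback keeps the same ring opening and closure but uses carbonyl addition in place of cross-coupling, at one oxidation level higher at C5. It sets out from 6 and 8. Iodine–magnesium exchange on 6 (iPrMgCl·LiCl, THF, −40 °C) should give [5-methoxy-6-(4-methoxyphenyl)-4-oxo-4H-pyran-3-yl]magnesium chloride F1. Addition of F1 to one carbonyl of 8 at −78 °C should give racemic 4-hydroxy-2,3-dimethoxy-4-[5-methoxy-6-(4-methoxyphenyl)-4-oxo-4H-pyran-3-yl]cyclobut-2-en-1-one F2. Heating in toluene at 110 °C under argon should open the ring and close it onto the pyranone C6 to give 5,8-dihydroxy-3,6,7-trimethoxy-2-(4-methoxyphenyl)-4H-chromen-4-one F3. One equivalent of MeI with K2CO3 in acetone should methylate the free 8-hydroxyl and spare the chelated 5-hydroxyl, giving 5-hydroxy-3,6,7,8-tetramethoxy-2-(4-methoxyphenyl)-4H-chromen-4-one F4. Tf2O/pyridine should then give 3,6,7,8-tetramethoxy-2-(4-methoxyphenyl)-4-oxo-4H-chromen-5-yl trifluoromethanesulfonate F5. Reduction with Pd(OAc)2/dppf and HCO2H/Et3N in DMF at 70 °C should remove the triflate and return to the route at 15.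

2. Step 7. The C–Cl bond may ionise with help from the 2-methoxy group, chloride may return at the methoxy-bearing carbon and chloromethane may be lost, so that the reagent collapses to the semisquarate during its preparation or before coupling. The fallback replaces the halide by a leaving group that releases no nucleophilic halide. It sets out from 9. Methyl chloroformate and pyridine in CH2Cl2 at 0 °C should give racemic 2,3-dimethoxy-4-oxocyclobut-2-en-1-yl methyl carbonate F6. F6 is then ionised by Pd2(dba)3/tri(2-furyl)phosphine in DMF at 50 °C in the presence of 7 (allylic carbonate–stannane coupling). This should give 11, and heating to 100 °C returns to the route at 14.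

3. Step 4. Iodination may go ortho to the methoxy group of the anisyl ring, or Ce(IV) may oxidise that ring by electron transfer, in place of substitution at the pyranone C5. The fallback installs the halogen by alkene addition and elimination without an oxidant. It sets out from 5. Br2 (1 equiv) in CH2Cl2 at 0 °C should add across the pyranone C5=C6 bond to give racemic trans-5,6-dibromo-3-methoxy-2-(4-methoxyphenyl)-5,6-dihydro-4H-pyran-4-one F7. Et3N should then remove HBr (the acidic C5–H and the C6 bromide) to give 5-bromo-3-methoxy-2-(4-methoxyphenyl)-4H-pyran-4-one F8. Stannylation of F8 under the conditions of step 5 returns to the route at 7.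

**Further compounds**

F1 | step 8 | [5-methoxy-6-(4-methoxyphenyl)-4-oxo-4H-pyran-3-yl]magnesium chloride | COc1ccc(-c2occ([Mg]Cl)c(=O)c2OC)cc1
F2 | step 8 | racemic 4-hydroxy-2,3-dimethoxy-4-[5-methoxy-6-(4-methoxyphenyl)-4-oxo-4H-pyran-3-yl]cyclobut-2-en-1-one | COc1ccc(-c2occ(C3(O)C(OC)=C(OC)C3=O)c(=O)c2OC)cc1
F3 | step 8 | 5,8-dihydroxy-3,6,7-trimethoxy-2-(4-methoxyphenyl)-4H-chromen-4-one | COc1ccc(-c2oc3c(O)c(OC)c(OC)c(O)c3c(=O)c2OC)cc1
F4 | step 8 | 5-hydroxy-3,6,7,8-tetramethoxy-2-(4-methoxyphenyl)-4H-chromen-4-one | COc1ccc(-c2oc3c(OC)c(OC)c(OC)c(O)c3c(=O)c2OC)cc1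
F5 | step 8 | 3,6,7,8-tetramethoxy-2-(4-methoxyphenyl)-4-oxo-4H-chromen-5-yl trifluoromethanesulfonate | COc1ccc(-c2oc3c(OC)c(OC)c(OC)c(OS(=O)(=O)C(F)(F)F)c3c(=O)c2OC)cc1
F6 | step 7 | racemic 2,3-dimethoxy-4-oxocyclobut-2-en-1-yl methyl carbonate | COC(=O)OC1C(OC)=C(OC)C1=O
F7 | step 4 | racemic trans-5,6-dibromo-3-methoxy-2-(4-methoxyphenyl)-5,6-dihydro-4H-pyran-4-one (one enantiomer drawn) | COc1ccc(C2=C(OC)C(=O)[C@@H](Br)[C@H](Br)O2)cc1
F8 | step 4 | 5-bromo-3-methoxy-2-(4-methoxyphenyl)-4H-pyran-4-one | COc1ccc(-c2occ(Br)c(=O)c2OC)cc1
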